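The target ⇒ (aromatic Claisen, retro-[3,3]) its O5 1,1-dimethylallyl ether ⇒ (Lindlar) the O5 1,1-dimethylpropargyl ether. The C6 prenyl group and the free 5-OH are released together, last, under neutral conditions.
That flavanone ⇒ open ring C (O1–C2–C3–C4–C4a–C8a) at O1–C2 and add a temporary CO2tBu at C3 ⇒ an acyclic, achiral E/Z arylidene β-keto ester. Forward: catalytic asymmetric oxa-Michael closure, then acidolysis and decarboxylation in the same flask.
Enabling feature: the acyl-bearing carbon C4a of ring A is flanked by two phenolic oxygens (O1 on C8a, O5 on C5), and the prenylated carbon C6 is ortho to O5. The C5 unit can therefore be parked on O5 through an O–C bond absent from the target, which leaves O1–H as the only nucleophile (this decides 6- versus 8-prenyl) and is later cleaved by the [3,3] shift. C3, α to C4=O, can carry a carboxyl that leaves as CO2.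
Arylidene β-keto ester ⇒ Knoevenagel of 4-tert-butoxybenzaldehyde with the aroylacetate ⇒ C-carboxylation of the acetophenone ⇒ desymmetrising mono-etherification of 2',6'-dihydroxy-4'-methoxyacetophenone.
Ring order: rings A and B are bought as arenes; ring C is the only ring built and is closed last.

Key step: step 4

Assumption: one of the two pseudo-enantiomeric cinchona thioureas is taken to deliver the (2S) product with this substrate; a calibration run settles the choice.

Step 1
Reactants: 1 2',6'-dihydroxy-4'-methoxyacetophenone; 2 3-chloro-3-methylbut-1-yne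
Product: 3 1-[2-hydroxy-4-methoxy-6-(2-methylbut-3-yn-2-yloxy)phenyl]ethanone
Conditions: K2CO3 (2 equiv), KI (cat.), CuI (cat.), DMF, 50 °C
Reagents that add atoms: none
Why: Copper-assisted Williamson-type O-propargylation: the two hydroxyls of 1 are equivalent by symmetry, so mono-etherification can give only one regioisomer, and the remaining hydroxyl is tied up in a hydrogen bond to the acetyl C=O, which should hold back a second alkylation.

Step 2
Reactants: 3 1-[2-hydroxy-4-methoxy-6-(2-methylbut-3-yn-2-yloxy)phenyl]ethanone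
Product: 4 tert-butyl 3-[2-hydroxy-4-methoxy-6-(2-methylbut-3-yn-2-yloxy)phenyl]-3-oxopropanoate
Conditions: LiHMDS (3.1 equiv), THF, −78 °C; Boc2O (1.05 equiv), −78 → 0 °C; cold 1 M HCl quench
Reagents that add atoms: di-tert-butyl dicarbonate, CC(C)(C)OC(=O)OC(=O)OC(C)(C)C
Why: Crossed Claisen-type C-acylation of the lithium polyanion of an o-hydroxyacetophenone by a dialkyl dicarbonate: the carbon enolate is the most nucleophilic site, any O-Boc product formed at the phenoxide should be relayed to carbon by a Baker–Venkataraman-type O-to-C transfer under the excess base, and the tert-butyl ester resists lactonisation to a 4-hydroxycoumarin.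

Step 3
Reactants: 4 tert-butyl 3-[2-hydroxy-4-methoxy-6-(2-methylbut-3-yn-2-yloxy)phenyl]-3-oxopropanoate; 5 4-tert-butoxybenzaldehyde
Product: 6 tert-butyl 3-(4-tert-butoxyphenyl)-2-[2-hydroxy-4-methoxy-6-(2-methylbut-3-yn-2-yloxy)benzoyl]prop-2-enoate (E/Z mixture, achiral)
Conditions: piperidine (20 mol %), AcOH (20 mol %), 4 Å MS, PhMe, rt
Reagents that add atoms: none
Why: Knoevenagel condensation of an active methylene compound with an aromatic aldehyde under piperidinium acetate catalysis; the alkene geometry need not be controlled because the next step is convergent, and the phenol is held back from early addition by its hydrogen bond to the ketone and by the buffered medium.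

Step 4
Reactants: 6 tert-butyl 3-(4-tert-butoxyphenyl)-2-[2-hydroxy-4-methoxy-6-(2-methylbut-3-yn-2-yloxy)benzoyl]prop-2-enoate (E/Z mixture)
Product: 9 (2S)-2-(4-hydroxyphenyl)-7-methoxy-5-(2-methylbut-3-yn-2-yloxy)chroman-4-one, via cyclised tert-butyl ester 7 (not isolated), via β-keto acid 8 (not isolated)
Conditions: 9-amino(9-deoxy)-epi-quinidine or -epi-quinine 3,5-bis(trifluoromethyl)phenyl thiourea (10 mol %, the pseudo-enantiomer that gives the (2S) product), PhMe, −25 °C; then TsOH·H2O (30 mol %), 80 °C, N2 sweep
Reagents that add atoms: none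
Why: The quinuclidine nitrogen of the bifunctional catalyst takes the O1–H proton while the thiourea binds the β-keto ester carbonyls, so the phenoxide adds to one face of the arylidene carbon (intramolecular oxa-Michael addition, 6-endo-trig closure of ring C) to give 7; TsOH then silences the amine and cleaves both tert-butyl groups as isobutene, and β-keto acid 8 loses CO2, which makes the otherwise reversible closure permanent. The closest known reaction type is the cinchona-thiourea-catalysed cyclisation of 2-hydroxyaryl alkylidene β-keto esters to flavanones with acid decarboxylation in the same flask. C2 is the only lasting stereocentre and is set by the catalyst, whereas C3 of 7 is a labile β-dicarbonyl centre whose epimers and enol all converge once the carboxyl leaves. The step is also stereoconvergent in the alkene, because E-6 and Z-6 interconvert by reversible conjugate addition and should funnel through the same catalyst-bound conformer. The selectivity needed is attack by O1 rather than O5 (it decides 6- versus 8-prenyl), and it is secured because O5 is blocked as the tertiary propargyl ether, so only O1–H can close. Chemoselectivity in the acid stage rests on the much slower ionisation of a tertiary propargylic ether compared with a tert-butyl ester or aryl tert-butyl ether, and the peri O5 substituent twists the aroyl group of 6 out of conjugation, which favours the closed form.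

Step 5
Reactants: 9 (2S)-2-(4-hydroxyphenyl)-7-methoxy-5-(2-methylbut-3-yn-2-yloxy)chroman-4-one
Product: 10 (2S)-2-(4-hydroxyphenyl)-7-methoxy-5-(2-methylbut-3-en-2-yloxy)chroman-4-one
Conditions: H2 (1 atm), Lindlar catalyst, quinoline (cat.), EtOAc, rt; short silica plug
Reagents that add atoms: none
Why: Lindlar semihydrogenation of a terminal alkyne stops at the vinyl group on the poisoned catalyst, and the neutral room-temperature medium leaves the ketone, the phenol and C2 untouched.

Step 6
Reactants: 10 (2S)-2-(4-hydroxyphenyl)-7-methoxy-5-(2-methylbut-3-en-2-yloxy)chroman-4-one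
Product: 12 target, via ortho-dienone 11 (not isolated)
Conditions: degassed PhMe, 110 °C (sealed tube)
Reagents that add atoms: none
Why: Aromatic Claisen rearrangement: the [3,3] shift can only reach C6 because the other ortho position of O5 (C4a) is fully substituted, allylic inversion turns the 1,1-dimethylallyl group into the linear prenyl group, dienone 11 tautomerises to the C4=O-chelated 5-OH phenol, and the gem-dimethyl-accelerated, base-free conditions should leave C2 unchanged.

Compound list
1 | 2',6'-dihydroxy-4'-methoxyacetophenone | CC(=O)c1c(O)cc(OC)cc1O | starting material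
2 | 3-chloro-3-methylbut-1-yne | C#CC(C)(C)Cl | starting material
3 | 1-[2-hydroxy-4-methoxy-6-(2-methylbut-3-yn-2-yloxy)phenyl]ethanone | CC(=O)c1c(O)cc(OC)cc1OC(C)(C)C#C | intermediate
4 | tert-butyl 3-[2-hydroxy-4-methoxy-6-(2-methylbut-3-yn-2-yloxy)phenyl]-3-oxopropanoate | CC(C)(C)OC(=O)CC(=O)c1c(O)cc(OC)cc1OC(C)(C)C#C | intermediate
5 | 4-tert-butoxybenzaldehyde | CC(C)(C)Oc1ccc(C=O)cc1 | starting material
6 | tert-butyl 3-(4-tert-butoxyphenyl)-2-[2-hydroxy-4-methoxy-6-(2-methylbut-3-yn-2-yloxy)benzoyl]prop-2-enoate (E/Z mixture) | CC(C)(C)OC(=O)C(=Cc1ccc(OC(C)(C)C)cc1)C(=O)c1c(O)cc(OC)cc1OC(C)(C)C#C | intermediate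
7 | tert-butyl (2S)-2-(4-tert-butoxyphenyl)-7-methoxy-5-(2-methylbut-3-yn-2-yloxy)-4-oxochromane-3-carboxylate (C3 epimers and enol, not isolated) | COc1cc2c(c(OC(C)(C)C#C)c1)C(=O)C(C(=O)OC(C)(C)C)[C@@H](c1ccc(OC(C)(C)C)cc1)O2 | intermediate
8 | (2S)-2-(4-hydroxyphenyl)-7-methoxy-5-(2-methylbut-3-yn-2-yloxy)-4-oxochromane-3-carboxylic acid (C3 epimers, not isolated) | COc1cc2c(c(OC(C)(C)C#C)c1)C(=O)C(C(=O)O)[C@@H](c1ccc(O)cc1)O2 | intermediate
9 | (2S)-2-(4-hydroxyphenyl)-7-methoxy-5-(2-methylbut-3-yn-2-yloxy)chroman-4-one | COc1cc2c(c(OC(C)(C)C#C)c1)C(=O)C[C@@H](c1ccc(O)cc1)O2 | intermediate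
10 | (2S)-2-(4-hydroxyphenyl)-7-methoxy-5-(2-methylbut-3-en-2-yloxy)chroman-4-one | COc1cc2c(c(OC(C)(C)C=C)c1)C(=O)C[C@@H](c1ccc(O)cc1)O2 | intermediate
11 | (2S)-2-(4-hydroxyphenyl)-7-methoxy-6-(3-methylbut-2-enyl)-2,3-dihydrochromene-4,5(6H)-dione (ortho-dienone, C6 transient and unassigned, not isolated) | COC1=CC2=C(C(=O)C1CC=C(C)C)C(=O)C[C@@H](c1ccc(O)cc1)O2 | intermediate
12 | (2S)-5-hydroxy-2-(4-hydroxyphenyl)-7-methoxy-6-(3-methylbut-2-enyl)chroman-4-one | COc1cc2c(c(O)c1CC=C(C)C)C(=O)C[C@@H](c1ccc(O)cc1)O2 | target

Total step count: 6. Longest linear sequence: 6 steps (1 → 3 → 4 → 6 → 9 → 10 → 12).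

Steps most likely to fail

Step 4. Facial selectivity may be poor, because the doubly activated acceptor on a twisted 2,6-dioxygenated aroyl group can close without the catalyst or reopen before the acid stage. The O5 ether may also be partly lost during acidolysis. The fallback sets out from 3 and returns at 9. Claisen–Schmidt condensation of 3 with 5 (KOH, EtOH, rt) would give the (E)-2'-hydroxychalcone F1. NaOAc in refluxing EtOH would close it to the racemic flavanone tert-butyl ether F2. A kinetic resolution by asymmetric transfer hydrogenation (Cp*RhCl[(R,R)-TsDPEN], HCO2H/Et3N, EtOAc, rt, stopped near half conversion) should leave the (2S)-flavanone tert-butyl ether F3 and reduce its antipode to the cis-(2R,4R)-flavan-4-ol F4. After chromatographic separation, brief acidolysis of F3 (TFA, CH2Cl2, 0 °C) would give 9.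

Step 3. Ring closure may start too early and without stereocontrol under the amine catalyst, and condensation with the electron-rich aldehyde may be slow. The fallback sets out from 4 and returns at 6. The phenol is masked first (TBSCl, imidazole, DMF, rt) to give the silyl-protected β-keto ester F5. The Knoevenagel condensation with 5 can then be forced (piperidine/AcOH, PhMe, Dean–Stark) to the silyl-protected arylidene β-keto ester F6, which cannot cyclise. Non-basic desilylation (Et3N·3HF, THF, 0 °C) would release 6 just before the key step.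

Step 6. The configuration at C2 may erode thermally by retro-oxa-Michael opening assisted by the free B-ring phenol, and the tertiary allyl ether may partly ionise with loss of the C5 unit. The fallback sets out from 10 and returns at 12. The 4'-OH is silylated (TBSCl, imidazole, CH2Cl2, rt) to the 4'-O-TBS allyl ether F7. With no free phenol left to bind the metal, the [3,3] shift can then be run as a Lewis-acid-catalysed Claisen rearrangement (Eu(fod)3 10 mol %, CHCl3, 60 °C) to the 4'-O-TBS 6-prenylflavanone F8. Et3N·3HF (THF, 0 °C) would then give 12.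

Further compounds
F1 | step 4 | (E)-3-(4-tert-butoxyphenyl)-1-[2-hydroxy-4-methoxy-6-(2-methylbut-3-yn-2-yloxy)phenyl]prop-2-en-1-one | CC(C)(C)Oc1ccc(/C=C/C(=O)c2c(O)cc(OC)cc2OC(C)(C)C#C)cc1
F2 | step 4 | rac-2-(4-tert-butoxyphenyl)-7-methoxy-5-(2-methylbut-3-yn-2-yloxy)chroman-4-one | COc1cc2c(c(OC(C)(C)C#C)c1)C(=O)CC(c1ccc(OC(C)(C)C)cc1)O2
F3 | step 4 | (2S)-2-(4-tert-butoxyphenyl)-7-methoxy-5-(2-methylbut-3-yn-2-yloxy)chroman-4-one | COc1cc2c(c(OC(C)(C)C#C)c1)C(=O)C[C@@H](c1ccc(OC(C)(C)C)cc1)O2
F4 | step 4 | (2R,4R)-2-(4-tert-butoxyphenyl)-7-methoxy-5-(2-methylbut-3-yn-2-yloxy)chroman-4-ol | COc1cc2c(c(OC(C)(C)C#C)c1)[C@H](O)C[C@H](c1ccc(OC(C)(C)C)cc1)O2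
F5 | step 3 | tert-butyl 3-[2-(tert-butyldimethylsilyloxy)-4-methoxy-6-(2-methylbut-3-yn-2-yloxy)phenyl]-3-oxopropanoate | CC(C)(C)OC(=O)CC(=O)c1c(O[Si](C)(C)C(C)(C)C)cc(OC)cc1OC(C)(C)C#C
F6 | step 3 | tert-butyl 3-(4-tert-butoxyphenyl)-2-[2-(tert-butyldimethylsilyloxy)-4-methoxy-6-(2-methylbut-3-yn-2-yloxy)benzoyl]prop-2-enoate (E/Z mixture) | CC(C)(C)OC(=O)C(=Cc1ccc(OC(C)(C)C)cc1)C(=O)c1c(O[Si](C)(C)C(C)(C)C)cc(OC)cc1OC(C)(C)C#C
F7 | step 6 | (2S)-2-[4-(tert-butyldimethylsilyloxy)phenyl]-7-methoxy-5-(2-methylbut-3-en-2-yloxy)chroman-4-one | COc1cc2c(c(OC(C)(C)C=C)c1)C(=O)C[C@@H](c1ccc(O[Si](C)(C)C(C)(C)C)cc1)O2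
F8 | step 6 | (2S)-2-[4-(tert-butyldimethylsilyloxy)phenyl]-5-hydroxy-7-methoxy-6-(3-methylbut-2-enyl)chroman-4-one | COc1cc2c(c(O)c1CC=C(C)C)C(=O)C[C@@H](c1ccc(O[Si](C)(C)C(C)(C)C)cc1)O2
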